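## Analysis of the target

Compound 25 is a single cyclohexane ring with no oxygen. Ring atoms are numbered C1–C6: C1 is quaternary (C7 methyl and the (Z)-chlorovinyl group C8=C9), C3 is a tertiary bromide that also carries the bromomethyl carbon C10, C4 and C6 are secondary chlorides, and C2 and C5 are methylenes. The four stereocentres are C1 (S), C3 (S), C4 (R) and C6 (S) in this numbering, i.e. (1S,2R,4S,5S)-1-bromo-1-(bromomethyl)-2,4-dichloro-5-[(Z)-2-chloroethenyl]-5-methylcyclohexane. Both chlorines, the C3 bromine and the chlorovinyl group lie on one face of the ring; the C7 methyl and C10 lie on the other. In the chair that keeps C7 and both chlorines equatorial, the chlorovinyl group and the C3 bromine are axial and syn. The sensitive groups are the vicinal dibromide with its tertiary C–Br (lost to phosphines, zinc, fluoride or base), the Z-chloroalkene (dehydrochlorinated by strong base) and the C4 chloride, which is allylic as long as C3=C10 exists. The synthesis is hard for three reasons: the C6 chlorine sits next to the quaternary stereocentre C1 on the more crowded face, so it must enter by inversion at a neopentyl-type carbon; C3 can only be set by a face-selective addition; and the target keeps no functional handle, so every oxygen used is scaffolding. The strategy rests on the two equal arms that join C1 to C4 (C1–C2–C3–C4 and C1–C6–C5–C4). With the halogens removed and a carbonyl at C4, the ring becomes a 4,4-disubstituted cyclohexa-2,5-dienone with enantiotopic arms and a prochiral C1, in which the β-carbon of one arm is C6, the carbonyl is C4 and the α-carbon of the other arm is C3.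

## Retrosynthetic reasoning

**25 ⇒ 24.** The C3–Br and C10–Br bonds are cut first. A vicinal dibromide would not survive the phosphines, ylide or fluoride used earlier, so it is made last by anti addition of bromine across the exocyclic C3=C10 of 24. The forward step must distinguish the 1,1-disubstituted alkene from the chloroalkene and must place bromide on C3 on the C8 face.

**24 ⇒ 23.** The C4–Cl bond is cut next. An allylic chloride next to an exocyclic methylene epimerises and transposes easily, so it is formed in the penultimate step from allylic alcohol 23 of opposite configuration at C4. The forward step must be a clean SN2 displacement without allylic shift.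

**23 ⇒ 22 ⇒ 21 ⇒ 20 ⇒ 19.** The C8=C9 bond is cut. The chlorovinyl group comes from aldehyde 21 by a one-carbon olefination, 21 from primary alcohol 20, and 20 from silyl ether 19. The basic olefination is placed here because neither the allylic chloride nor the dibromide exists yet and the C6 chloride tolerates it. The C4 oxygen is carried as an acetate through 19–22 so that it is not oxidised.

**19 ⇒ 18 ⇒ 17.** The C6–Cl bond is cut to the C6 alcohol 18 of opposite configuration. This is done before C4 is chlorinated, because the forcing conditions and free chloride would scramble an allylic chloride. It is done while C8 is still silylated, because a free C8 alkoxide lies on the rear side of the activated C6–O bond and would close an oxetane. Monoacetate 18 comes from diol 17 by acylating the unhindered allylic hydroxyl; the C6 hydroxyl, flanked by C1, reacts much more slowly.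

**17 ⇒ 15 ⇒ 11.** The C4–H bond and the C3–C10 bond are cut. Diol 17 arises by 1,2-reduction of α-methylene ketone 15, which sets the C4 oxygen cis to the C6 oxygen. Ketone 15 comes from enone 11 by conjugate reduction, capture of enolate 12 at C3 by a one-carbon iminium electrophile (13) and elimination through 14. The enolate is formed only towards C3 because it derives from the remaining enone arm. C10 is the only carbon that does not come from the arene or the methyl group.

**11 ⇒ 10 ⇒ 9.** The silyl group is removed and the C5–O bond is restored. Hydroxy enone 10 comes from epoxy enone 9 by reductive cleavage of the C–O bond α to the carbonyl. This removes the oxygen from C5, which is a methylene in 25, and leaves the C6–O bond and its configuration untouched.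

**9 ⇒ 8.** The C5–O and C6–O bonds are cut. This is the key disconnection: it returns the achiral, flat dienone 8, and the forward epoxidation of one enantiotopic arm sets C1, C5 and C6 in one catalytic step without forming any C–C bond.

**8 ⇒ 7 ⇒ 5 ⇒ 4 ⇒ 1 + 2 (+ 6).** Dienone 8 comes from diene 7 by oxidation of the doubly allylic methylene. Diene 7 is the silyl ether (from 6) of alcohol 5, which is the reduction product of acid 4. Acid 4 arises from benzoic acid 1 and iodomethane 2 by reductive alkylation through dianion 3, which forms the C1–C7 bond and creates C1 as a still achiral quaternary carbon.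

## Alternatives that were turned down

**Alternative 1:** The ring is opened at C4–C5. The prochiral diacetyl enal A2 would be cyclised by a chiral amine, which converts one of the two enantiotopic acetyl groups into its enamine; that enamine adds to the C4 aldehyde to give ketol A1.
- For: one C–C bond formation closes the ring, sets C1 and C4, and delivers the C3=C10 methylene and the C4 hydroxyl (cis to C7) already in place. On this point it is stronger than the chosen route, which needs a reductive methylenation and a separate carbonyl reduction for the same array.
- Against: the acceptor in A2 is an α-substituted acrolein. The amine should condense with it (iminium ion) faster than with a hindered methyl ketone next to a quaternary carbon, and the enamine can also add 1,4 to C10, which closes a six-membered ring as well.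
- Against: A1 is a β-hydroxy ketone prone to dehydration. C6 arrives as a ketone beside the quaternary carbon, so it must still be reduced face-selectively and then substituted with inversion. C8 arrives as an acetyl group, which reaches a Z-chlorovinyl group only through an alkyne, a chloroalkyne and a cis reduction.
- Comparison: more steps on both sides of the key step and an unresolved chemoselectivity problem. The chosen strategy offers a four-step precursor and a C6 oxygen of defined configuration.

**Alternative 2:** The ring is opened at C3–C4. The ynal A4 would be cyclised with Ni(cod)2 (zerovalent nickel), a phosphine and a trialkylsilane: oxidative cyclisation of alkyne and aldehyde to an oxanickelacycle, σ-bond metathesis with the silane and reductive elimination give A3, which carries the exocyclic methylene and a C4 silyl ether.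
- For: the methylene carbinol is made directly, and the three oxygens of A3 carry three different protecting groups. The C4/C6 differentiation, which costs the chosen route an acylation and a deacylation, is free here; on this point the alternative is stronger.
- Against: the cyclisation creates only C4. The adjacent quaternary C1 and secondary C6 stereocentres of A4 must be built in the open chain by separate asymmetric steps (roughly seven to nine steps to A4).
- Against: the C4 configuration depends on 1,3-induction from C6 across the forming ring, and the terminal alkyne invites oligomerisation. The end game, including the inversion at C6, is unchanged.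
- Comparison: longer, with stereochemical risk spread over several steps. The chosen route sets C1, C5 and C6 together from an achiral precursor.

**Alternative 3:** The ring is opened at C4–C5 and C5–C6, with nitromethane A7 as C5. Dialdehyde A6 and A7 would undergo two reversible Henry additions under base to give the all-equatorial nitro diol A5.
- For: cheap reagents, and thermodynamic control of three stereocentres relative to C1 without a chiral catalyst. As a ring closure this is more robust than a catalytic desymmetrisation.
- Against: C1 is not set in the key step. A6 is chiral and would have to be made as a single enantiomer with its quaternary α-carbon.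
- Against: C5 of the target is a methylene. The nitro group must be removed from a secondary carbon between two oxygenated carbons, where radical denitration is poor and any hydroxyl activation invites retro-Henry cleavage or nitroalkene formation.
- Against: both hydroxyls of A5 are cis to C7, so both still need inversion, and the C3 ketal needs hydrolysis and methylenation.
- Comparison: more steps, one C–N bond made only to be broken, and the quaternary centre unsolved. In the chosen route C5 is free of substituents as soon as the epoxide is opened.

Key step: step 5

Remark: locants C1–C10 in the text are those of the analysis; "C7 face" means the ring face that carries the C7 methyl.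

Remark (assumption): the absolute sense of induction of the amine catalyst on 8 must be assigned in the first experiment; the quinine- and quinidine-derived catalysts are pseudoenantiomers, and the one that delivers 9 is used.

## Route

Step 1
Reactants: 1 benzoic acid; 2 iodomethane
Product: 4 1-methylcyclohexa-2,5-diene-1-carboxylic acid, via dilithium dianion 3 (not isolated)
Conditions: Li, NH3(l), THF, −78 °C; MeI; aq HCl
Reagents that add atoms: none
Why: Birch reduction–alkylation: two-electron reduction and para-protonation give dianion 3, which is methylated at the carboxylate-bearing carbon to give the 1,1-disubstituted 1,4-diene; no stereocentre is formed.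

Step 2
Reactants: 4 1-methylcyclohexa-2,5-diene-1-carboxylic acid
Product: 5 (1-methylcyclohexa-2,5-dien-1-yl)methanol
Conditions: LiAlH4, THF, 0 °C → rt
Reagents that add atoms: none
Why: LiAlH4 reduction of a carboxylic acid to the primary alcohol; the unconjugated diene is inert to hydride.

Step 3
Reactants: 5 (1-methylcyclohexa-2,5-dien-1-yl)methanol; 6 tert-butyl(chloro)diphenylsilane
Product: 7 tert-butyl[(1-methylcyclohexa-2,5-dien-1-yl)methoxy]diphenylsilane
Conditions: imidazole, DMF, rt
Reagents that add atoms: none
Why: Standard silylation of a primary alcohol; the bulky silyl ether is meant to make the C8 side of C1 the larger one in step 5 and to last until step 12.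

Step 4
Reactants: 7 tert-butyl[(1-methylcyclohexa-2,5-dien-1-yl)methoxy]diphenylsilane
Product: 8 4-{[tert-butyl(diphenyl)silyl]oxymethyl}-4-methylcyclohexa-2,5-dien-1-one
Conditions: CrO3, 3,5-dimethylpyrazole, CH2Cl2, −20 °C
Reagents that add atoms: chromium trioxide, O=[Cr](=O)=O
Why: Allylic C–H oxidation with the CrO3–3,5-dimethylpyrazole complex; the doubly allylic methylene is the only activated position, and the quaternary C1 blocks aromatisation, so the cross-conjugated dienone should result.

Step 5
Reactants: 8 4-{[tert-butyl(diphenyl)silyl]oxymethyl}-4-methylcyclohexa-2,5-dien-1-one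
Product: 9 (1S,5S,6S)-5-{[tert-butyl(diphenyl)silyl]oxymethyl}-5-methyl-7-oxabicyclo[4.1.0]hept-3-en-2-one
Conditions: 9-amino-9-deoxy-epi-quinine·2CF3CO2H (10 mol %), 50% aq H2O2 (1.1 equiv), 1,4-dioxane, 35 °C
Reagents that add atoms: hydrogen peroxide, OO
Why: The amine salt condenses with the C4 carbonyl of 8 to a cross-conjugated iminium ion; hydroperoxide, held by the protonated quinuclidine of the catalyst, adds to the β-carbon C6 of one arm, and the resulting enamine carbon C5 then attacks the proximal peroxide oxygen with loss of hydroxide, closing the oxirane in a 3-exo-tet mode at oxygen before hydrolysis frees the catalyst. The closest known reaction type is the amine-salt-catalysed Weitz–Scheffer epoxidation of cyclic enones with H2O2 (4,4-disubstituted cyclohexenones included), together with catalytic desymmetrisation of 4,4-disubstituted cyclohexadienones by addition to one arm. C6 and C5 are controlled by the catalyst, which fixes the absolute sense of attack at the β-carbon, and C1 becomes stereogenic at the same moment because only one arm reacts. Attack on the C7 face at C6 and attack on the C7 face at C2 are enantiomeric events, so the catalyst-preferred sense allows C7-face attack on one arm only, and the substrate preference for attack anti to the silyloxymethyl group then selects that arm, making 9 the matched product with the oxirane cis to C7. The step therefore needs arm selection by the catalyst and C7-face over C8-face attack, secured by the size difference between CH2OSi(t-Bu)Ph2 and CH3 on C1; the mismatched combination would give a diastereomer, not the enantiomer, and should be separable. Over-epoxidation is held back by using about one equivalent of H2O2, since epoxy enone 9 is the poorer acceptor.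

Step 6
Reactants: 9 (1S,5S,6S)-5-{[tert-butyl(diphenyl)silyl]oxymethyl}-5-methyl-7-oxabicyclo[4.1.0]hept-3-en-2-one
Product: 10 (4S,5R)-4-{[tert-butyl(diphenyl)silyl]oxymethyl}-5-hydroxy-4-methylcyclohex-2-en-1-one
Conditions: (PhSe)2, NaBH4, EtOH, 0 °C; AcOH; then 9, 0 °C → rt
Reagents that add atoms: none
Why: Organoselenium-mediated reductive opening of an α,β-epoxy ketone: selenolate opens the oxirane at the α-carbon C5, a second selenolate removes selenium to give the enol, and AcOH protonates it; the C6–O bond is not touched, so C6 keeps its configuration. The enone β-carbon C2 is neopentylic, so conjugate addition of selenolate there should be slow and reversible.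

Step 7
Reactants: 10 (4S,5R)-4-{[tert-butyl(diphenyl)silyl]oxymethyl}-5-hydroxy-4-methylcyclohex-2-en-1-one
Product: 11 (4S,5R)-4-{[tert-butyl(diphenyl)silyl]oxymethyl}-4-methyl-5-(triethylsilyloxy)cyclohex-2-en-1-one
Conditions: Et3SiCl, imidazole, DMF, 0 °C
Reagents that add atoms: chlorotriethylsilane, CC[Si](Cl)(CC)CC
Why: Silylation under mild conditions; it blocks retro-aldol cleavage and β-elimination of the β-hydroxy ketone during the enolate chemistry of step 8.

Step 8
Reactants: 11 (4S,5R)-4-{[tert-butyl(diphenyl)silyl]oxymethyl}-4-methyl-5-(triethylsilyloxy)cyclohex-2-en-1-one; 2 iodomethane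
Product: 15 (4S,5R)-4-{[tert-butyl(diphenyl)silyl]oxymethyl}-4-methyl-2-methylidene-5-(triethylsilyloxy)cyclohexan-1-one, via lithium enolate 12 (not isolated), via Mannich base 13 (not isolated), via trimethylammonium iodide 14 (not isolated)
Conditions: LiBH(s-Bu)3, THF, −78 °C; CH2=NMe2+ I−, −78 °C → rt; MeI, rt; sat. aq NaHCO3, CH2Cl2
Reagents that add atoms: N,N-dimethylmethyleneiminium iodide (Eschenmoser's salt), C=[N+](C)C.[I-]
Why: 1,4-Hydride addition to the enone gives enolate 12 only towards C3, a Mannich reaction installs C10, and quaternisation of the crude amine followed by E1cB elimination of trimethylamine gives the α-methylene ketone; the transient C3 stereocentre is lost in the elimination. The mild bicarbonate base is chosen so that the β-silyloxy group at C6 is not eliminated.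

Step 9
Reactants: 15 (4S,5R)-4-{[tert-butyl(diphenyl)silyl]oxymethyl}-4-methyl-2-methylidene-5-(triethylsilyloxy)cyclohexan-1-one
Product: 17 (1S,3R,4S)-4-{[tert-butyl(diphenyl)silyl]oxymethyl}-4-methyl-6-methylidenecyclohexane-1,3-diol, via triethylsilyl ether 16 (not isolated)
Conditions: NaBH4, CeCl3·7H2O, MeOH, −78 °C; then 1 M aq HCl, 0 °C → rt
Reagents that add atoms: none
Why: Luche 1,2-reduction of the exocyclic enone: hydride should come from the face opposite C7 in both chairs (axial attack when the C6 silyloxy group is equatorial, equatorial attack when it is axial and blocks the axial path), which puts the C4 hydroxyl cis to the C6 oxygen. Dilute acid then cleaves only the triethylsilyl ether.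

Step 10
Reactants: 17 (1S,3R,4S)-4-{[tert-butyl(diphenyl)silyl]oxymethyl}-4-methyl-6-methylidenecyclohexane-1,3-diol
Product: 18 (1S,4S,5R)-4-{[tert-butyl(diphenyl)silyl]oxymethyl}-5-hydroxy-4-methyl-2-methylidenecyclohexyl acetate
Conditions: AcCl (1.05 equiv), 2,4,6-collidine, CH2Cl2, −78 °C
Reagents that add atoms: acetyl chloride, CC(Cl)=O
Why: Sterically controlled mono-acylation: the C6 hydroxyl is neopentylic and flanked by the quaternary C1, so the allylic C4 hydroxyl should react first.

Step 11
Reactants: 18 (1S,4S,5R)-4-{[tert-butyl(diphenyl)silyl]oxymethyl}-5-hydroxy-4-methyl-2-methylidenecyclohexyl acetate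
Product: 19 (1S,4S,5S)-4-{[tert-butyl(diphenyl)silyl]oxymethyl}-5-chloro-4-methyl-2-methylidenecyclohexyl acetate
Conditions: PPh3, CCl4, MeCN, 70 °C
Reagents that add atoms: tetrachloromethane, ClC(Cl)(Cl)Cl
Why: Appel chlorination: the C6 oxyphosphonium ion is displaced by chloride with inversion, which puts chlorine on the C8 face; phosphorus activation is the deoxychlorination that converts neopentyl-type alcohols without skeletal rearrangement. In the chair with the oxyphosphonium group equatorial there is no antiperiplanar hydrogen for E2, and the cis C4 acetate cannot attack C6 from the rear.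

Step 12
Reactants: 19 (1S,4S,5S)-4-{[tert-butyl(diphenyl)silyl]oxymethyl}-5-chloro-4-methyl-2-methylidenecyclohexyl acetate
Product: 20 (1S,4S,5S)-5-chloro-4-(hydroxymethyl)-4-methyl-2-methylidenecyclohexyl acetate
Conditions: Bu4NF, AcOH, THF, rt → 40 °C
Reagents that add atoms: none
Why: Fluoride cleavage of the silyl ether, buffered so that the acetate stays; the C6 chlorine is now cis to C8, so the freed hydroxyl has no rear-side access to C6 and no antiperiplanar arrangement for fragmentation.

Step 13
Reactants: 20 (1S,4S,5S)-5-chloro-4-(hydroxymethyl)-4-methyl-2-methylidenecyclohexyl acetate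
Product: 21 (1S,4S,5S)-5-chloro-4-formyl-4-methyl-2-methylidenecyclohexyl acetate
Conditions: Dess–Martin periodinane, NaHCO3, CH2Cl2, 0 °C → rt
Reagents that add atoms: none
Why: Dess–Martin oxidation of a primary alcohol; the aldehyde has no α-hydrogen, so it cannot enolise or lose HCl.

Step 14
Reactants: 21 (1S,4S,5S)-5-chloro-4-formyl-4-methyl-2-methylidenecyclohexyl acetate
Product: 22 (1S,4S,5S)-5-chloro-4-[(Z)-2-chloroethenyl]-4-methyl-2-methylidenecyclohexyl acetate
Conditions: [Ph3PCH2Cl]Cl, NaN(SiMe3)2 (slightly less than 1 equiv per salt), THF, −78 → 0 °C
Reagents that add atoms: (chloromethyl)triphenylphosphonium chloride, ClC[P+](c1ccccc1)(c1ccccc1)c1ccccc1.[Cl-]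
Why: Wittig chloromethylenation with the non-stabilised ylide under lithium-free conditions; kinetic formation of the cis-oxaphosphetane should favour the Z-chloroalkene, and the E isomer is to be removed by chromatography. The ylide is pre-formed with a slight deficit of base so that the acetate is not enolised.

Step 15
Reactants: 22 (1S,4S,5S)-5-chloro-4-[(Z)-2-chloroethenyl]-4-methyl-2-methylidenecyclohexyl acetate
Product: 23 (1S,4S,5S)-5-chloro-4-[(Z)-2-chloroethenyl]-4-methyl-2-methylidenecyclohexan-1-ol
Conditions: K2CO3, MeOH, 0 °C
Reagents that add atoms: none
Why: Base-catalysed transesterification; carbonate in methanol is too weak a base to dehydrochlorinate the Z-chloroalkene or the secondary chloride.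

Step 16
Reactants: 23 (1S,4S,5S)-5-chloro-4-[(Z)-2-chloroethenyl]-4-methyl-2-methylidenecyclohexan-1-ol
Product: 24 (1S,2S,4R)-2,4-dichloro-1-[(Z)-2-chloroethenyl]-1-methyl-5-methylidenecyclohexane
Conditions: PPh3 (1.05 equiv), Cl3CC(O)CCl3, CH2Cl2, −20 → 0 °C
Reagents that add atoms: hexachloroacetone, ClC(Cl)(Cl)C(=O)C(Cl)(Cl)Cl
Why: Appel-type chlorination of an allylic alcohol with PPh3–hexachloroacetone, a fast low-temperature SN2 collapse of the oxyphosphonium ion that is known to go with inversion and little allylic transposition; it puts the C4 chlorine on the C8 face. The allylic chloride is taken on at once because it could ionise or shift on standing.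

Step 17
Reactants: 24 (1S,2S,4R)-2,4-dichloro-1-[(Z)-2-chloroethenyl]-1-methyl-5-methylidenecyclohexane
Product: 25 (1S,2R,4S,5S)-1-bromo-1-(bromomethyl)-2,4-dichloro-5-[(Z)-2-chloroethenyl]-5-methylcyclohexane
Conditions: Br2 (1.0 equiv), CH2Cl2, −78 °C, dark
Reagents that add atoms: bromine, BrBr
Why: Electrophilic anti addition of bromine: the 1,1-disubstituted alkene is much more nucleophilic than the chloroalkene and should react alone. In the chair with C7 and both chlorines equatorial, bromide should open the bromonium ion at the tertiary C3 along the axial line, giving axial C3–Br on the C8 face and equatorial C10; this is also the more stable C3 epimer, since bromine is smaller than bromomethyl in the position syn to the axial chlorovinyl group.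

## Compound list

1 | benzoic acid | OC(=O)c1ccccc1 | starting material
2 | iodomethane | CI | starting material
3 | dilithium salt of the Birch dianion of benzoic acid (cyclohexa-2,5-dien-1-ylidenemethanediolate) | [Li+].[Li+].[O-]C([O-])=C1C=CCC=C1 | intermediate
4 | 1-methylcyclohexa-2,5-diene-1-carboxylic acid | CC1(C(=O)O)C=CCC=C1 | intermediate
5 | (1-methylcyclohexa-2,5-dien-1-yl)methanol | CC1(CO)C=CCC=C1 | intermediate
6 | tert-butyl(chloro)diphenylsilane | CC(C)(C)[Si](Cl)(c1ccccc1)c1ccccc1 | starting material
7 | tert-butyl[(1-methylcyclohexa-2,5-dien-1-yl)methoxy]diphenylsilane | CC1(CO[Si](c2ccccc2)(c2ccccc2)C(C)(C)C)C=CCC=C1 | intermediate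
8 | 4-{[tert-butyl(diphenyl)silyl]oxymethyl}-4-methylcyclohexa-2,5-dien-1-one | CC1(CO[Si](c2ccccc2)(c2ccccc2)C(C)(C)C)C=CC(=O)C=C1 | intermediate
9 | (1S,5S,6S)-5-{[tert-butyl(diphenyl)silyl]oxymethyl}-5-methyl-7-oxabicyclo[4.1.0]hept-3-en-2-one (oxirane cis to the methyl group) | C[C@@]1(CO[Si](c2ccccc2)(c2ccccc2)C(C)(C)C)C=CC(=O)[C@H]2O[C@@H]12 | intermediate
10 | (4S,5R)-4-{[tert-butyl(diphenyl)silyl]oxymethyl}-5-hydroxy-4-methylcyclohex-2-en-1-one (hydroxyl cis to the methyl group) | C[C@@]1(CO[Si](c2ccccc2)(c2ccccc2)C(C)(C)C)C=CC(=O)C[C@H]1O | intermediate
11 | (4S,5R)-4-{[tert-butyl(diphenyl)silyl]oxymethyl}-4-methyl-5-(triethylsilyloxy)cyclohex-2-en-1-one | C[C@@]1(CO[Si](c2ccccc2)(c2ccccc2)C(C)(C)C)C=CC(=O)C[C@H]1O[Si](CC)(CC)CC | intermediate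
12 | lithium (4S,5R)-4-{[tert-butyl(diphenyl)silyl]oxymethyl}-4-methyl-5-(triethylsilyloxy)cyclohex-1-en-1-olate | [Li+].C[C@@]1(CO[Si](c2ccccc2)(c2ccccc2)C(C)(C)C)CC=C([O-])C[C@H]1O[Si](CC)(CC)CC | intermediate
13 | (4S,5R)-4-{[tert-butyl(diphenyl)silyl]oxymethyl}-2-[(dimethylamino)methyl]-4-methyl-5-(triethylsilyloxy)cyclohexan-1-one (both C2 epimers) | C[C@@]1(CO[Si](c2ccccc2)(c2ccccc2)C(C)(C)C)CC(CN(C)C)C(=O)C[C@H]1O[Si](CC)(CC)CC | intermediate
14 | {[(4R,5S)-5-{[tert-butyl(diphenyl)silyl]oxymethyl}-5-methyl-2-oxo-4-(triethylsilyloxy)cyclohexyl]methyl}trimethylazanium iodide (both C1 epimers) | [I-].C[C@@]1(CO[Si](c2ccccc2)(c2ccccc2)C(C)(C)C)CC(C[N+](C)(C)C)C(=O)C[C@H]1O[Si](CC)(CC)CC | intermediate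
15 | (4S,5R)-4-{[tert-butyl(diphenyl)silyl]oxymethyl}-4-methyl-2-methylidene-5-(triethylsilyloxy)cyclohexan-1-one | C[C@@]1(CO[Si](c2ccccc2)(c2ccccc2)C(C)(C)C)CC(=C)C(=O)C[C@H]1O[Si](CC)(CC)CC | intermediate
16 | (1S,4S,5R)-4-{[tert-butyl(diphenyl)silyl]oxymethyl}-4-methyl-2-methylidene-5-(triethylsilyloxy)cyclohexan-1-ol | C[C@@]1(CO[Si](c2ccccc2)(c2ccccc2)C(C)(C)C)CC(=C)[C@@H](O)C[C@H]1O[Si](CC)(CC)CC | intermediate
17 | (1S,3R,4S)-4-{[tert-butyl(diphenyl)silyl]oxymethyl}-4-methyl-6-methylidenecyclohexane-1,3-diol (both hydroxyls cis to the methyl group) | C[C@@]1(CO[Si](c2ccccc2)(c2ccccc2)C(C)(C)C)CC(=C)[C@@H](O)C[C@H]1O | intermediate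
18 | (1S,4S,5R)-4-{[tert-butyl(diphenyl)silyl]oxymethyl}-5-hydroxy-4-methyl-2-methylidenecyclohexyl acetate | C[C@@]1(CO[Si](c2ccccc2)(c2ccccc2)C(C)(C)C)CC(=C)[C@@H](OC(C)=O)C[C@H]1O | intermediate
19 | (1S,4S,5S)-4-{[tert-butyl(diphenyl)silyl]oxymethyl}-5-chloro-4-methyl-2-methylidenecyclohexyl acetate (chlorine trans to the methyl group) | C[C@@]1(CO[Si](c2ccccc2)(c2ccccc2)C(C)(C)C)CC(=C)[C@@H](OC(C)=O)C[C@@H]1Cl | intermediate
20 | (1S,4S,5S)-5-chloro-4-(hydroxymethyl)-4-methyl-2-methylidenecyclohexyl acetate | C[C@@]1(CO)CC(=C)[C@@H](OC(C)=O)C[C@@H]1Cl | intermediate
21 | (1S,4S,5S)-5-chloro-4-formyl-4-methyl-2-methylidenecyclohexyl acetate | C[C@@]1(C=O)CC(=C)[C@@H](OC(C)=O)C[C@@H]1Cl | intermediate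
22 | (1S,4S,5S)-5-chloro-4-[(Z)-2-chloroethenyl]-4-methyl-2-methylidenecyclohexyl acetate | C[C@@]1(/C=C\Cl)CC(=C)[C@@H](OC(C)=O)C[C@@H]1Cl | intermediate
23 | (1S,4S,5S)-5-chloro-4-[(Z)-2-chloroethenyl]-4-methyl-2-methylidenecyclohexan-1-ol | C[C@@]1(/C=C\Cl)CC(=C)[C@@H](O)C[C@@H]1Cl | intermediate
24 | (1S,2S,4R)-2,4-dichloro-1-[(Z)-2-chloroethenyl]-1-methyl-5-methylidenecyclohexane | C[C@@]1(/C=C\Cl)CC(=C)[C@H](Cl)C[C@@H]1Cl | intermediate
25 | (1S,2R,4S,5S)-1-bromo-1-(bromomethyl)-2,4-dichloro-5-[(Z)-2-chloroethenyl]-5-methylcyclohexane | C[C@@]1(/C=C\Cl)C[C@@](Br)(CBr)[C@H](Cl)C[C@@H]1Cl | target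

## Step count and least certain steps

Total step count: 17. Longest linear sequence: 17 steps (from benzoic acid 1; the route is fully linear).

**Step 5 (key step).** The most likely failure is poor facial selectivity on the flat dienone: the methyl and silyloxymethyl faces differ only beyond the first carbon, so the matched pathway may not dominate and the yield of 9 would fall. A second weakness is slow condensation of the amine with the cross-conjugated ketone, which would let uncatalysed, unselective epoxidation compete.
Fallback: the approach changes from C–O to C–B bond formation on the same arm. Setting out from 8, a copper-catalysed asymmetric conjugate borylation (CuCl, NaOt-Bu, a chiral bisphosphine, B2pin2, MeOH, THF), the known desymmetrising tool for cyclic enones, should give the β-boryl enone F1 with boron on the C7 face of C6. Oxidation of the C–B bond with retention (NaBO3·4H2O, THF–H2O, 0 °C) would then give the hydroxy enone directly. The fallback returns to the route at 10, and step 6 is no longer needed.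

**Step 11 (C6 chlorination).** The most likely failure is that the oxyphosphonium ion does not collapse by SN2 at the neopentyl-type C6 and instead eliminates towards C5 or undergoes a ring-contracting 1,2-shift at the temperature needed.
Fallback: activation and displacement are separated. Setting out from 18, triflation (Tf2O, pyridine, CH2Cl2, −40 °C) would give the C6 triflate F2. This is displaced at −20 °C → rt by free chloride (Bu4NCl, toluene–MeCN) with inversion, before the thermal pathways of the phosphonium route can operate. The equatorial triflate again has no antiperiplanar hydrogen. The fallback returns at 19.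

**Step 17 (dibromination).** The most likely failure is poor facial selectivity in the capture of bromide at C3. The axial line of attack runs past the axial chlorovinyl group, and the allylic chlorine at C4 weakens the preference for opening at the tertiary carbon, so bromine could end up on the wrong face of C3.
Fallback: the approach changes from kinetic capture to thermodynamic selection. Vicinal dibromides interconvert through the bromonium–bromide ion pair (1,2-interchange of the two bromines, which inverts C3). Warming the product mixture in a polar solvent with a bromide salt should therefore enrich the more stable isomer, which is 25, because it keeps the smaller bromine in the axial position. Material that resists equilibration is returned to 24 by debromination with Zn in AcOH–Et2O and brominated again. The fallback sets out from the dibromide mixture and ends at 25 or back at 24; it makes no new compound.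

**Step 14 (chloromethylenation).** The most likely failure is low Z selectivity. Chloromethylene ylides are less Z-selective than their iodo analogues, and the hindered α-quaternary aldehyde needs warming, which erodes kinetic control.
Fallback: the geometry is taken from a syn reduction instead of from the Wittig reaction. Setting out from 21, homologation with dimethyl (1-diazo-2-oxopropyl)phosphonate (K2CO3, MeOH) would give the alkynol F3; the acetate is lost in the same pot, which is acceptable because it is removed in step 15 anyway. Chlorination of the acetylide (n-BuLi, 2 equiv, THF, −78 °C; N-chlorosuccinimide) would give the chloroalkynol F4. Diimide generated from 2-nitrobenzenesulfonylhydrazide and Et3N should reduce the electron-poor chloroalkyne faster than the hindered exocyclic alkene and deliver the Z-chloroalkene only. The fallback returns at 23.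

## Further compounds

F1 | step 5 | (4S,5R)-4-{[tert-butyl(diphenyl)silyl]oxymethyl}-4-methyl-5-(4,4,5,5-tetramethyl-1,3,2-dioxaborolan-2-yl)cyclohex-2-en-1-one | C[C@@]1(CO[Si](c2ccccc2)(c2ccccc2)C(C)(C)C)C=CC(=O)C[C@H]1B3OC(C)(C)C(C)(C)O3
F2 | step 11 | (1S,4S,5R)-4-{[tert-butyl(diphenyl)silyl]oxymethyl}-4-methyl-2-methylidene-5-(trifluoromethanesulfonyloxy)cyclohexyl acetate | C[C@@]1(CO[Si](c2ccccc2)(c2ccccc2)C(C)(C)C)CC(=C)[C@@H](OC(C)=O)C[C@H]1OS(=O)(=O)C(F)(F)F
F3 | step 14 | (1S,4S,5S)-5-chloro-4-ethynyl-4-methyl-2-methylidenecyclohexan-1-ol | C[C@@]1(C#C)CC(=C)[C@@H](O)C[C@@H]1Cl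
F4 | step 14 | (1S,4S,5S)-5-chloro-4-(chloroethynyl)-4-methyl-2-methylidenecyclohexan-1-ol | C[C@@]1(C#CCl)CC(=C)[C@@H](O)C[C@@H]1Cl
F0 | step 17 | none | none
A1 | alternative 1 | 2-acetyl-5-hydroxy-2-methyl-4-methylidenecyclohexan-1-one (hydroxyl cis to the methyl group) | C[C@@]1(C(C)=O)CC(=C)[C@@H](O)CC1=O
A2 | alternative 1 | 4,4-diacetyl-2-methylidenepentanal | CC(=O)C(C)(CC(=C)C=O)C(C)=O
A3 | alternative 2 | methylidenecyclohexane with C4 triethylsilyloxy and C6 tert-butyldimethylsilyloxy groups cis to the methyl group and a 4-methoxybenzyloxymethyl group on C1 | C[C@@]1(COCc2ccc(OC)cc2)CC(=C)[C@@H](O[Si](CC)(CC)CC)C[C@H]1O[Si](C)(C)C(C)(C)C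
A4 | alternative 2 | 3-(tert-butyldimethylsilyloxy)-4-[(4-methoxybenzyl)oxymethyl]-4-methylhept-6-ynal | C[C@@]([C@H](O[Si](C)(C)C(C)(C)C)CC=O)(COCc1ccc(OC)cc1)CC#C
A5 | alternative 3 | all-equatorial 5-nitrocyclohexane-4,6-diol with a dioxolane at C3 and a tert-butyldimethylsilyloxymethyl group on C1 | C[C@@]1(CO[Si](C)(C)C(C)(C)C)CC2(OCCO2)[C@@H](O)[C@H]([N+](=O)[O-])[C@H]1O
A6 | alternative 3 | 2-[3-(tert-butyldimethylsilyloxy)-2-formyl-2-methylpropyl]-1,3-dioxolane-2-carbaldehyde | C[C@@](C=O)(CO[Si](C)(C)C(C)(C)C)CC1(C=O)OCCO1
A7 | alternative 3 | nitromethane | C[N+](=O)[O-]
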